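Add D and X together and hold the sum against the E charged: that was the one count I carried through these flasks.

| flask | L | E | Q | remark | time |
|---|---|---|---|---|---|
| north-east | 0.50 M (fed, over 50 s) | 0.60 M | 18 mM | run made earlier; the fed solution adds 0.25 times the starting volume |  |
| spring | 0.50 M | 0.150 M | 12 mM | everything together at the start, the whole solution of L included, so that from the start the volume is larger by 0.25 times the starting volume | 15 min |
| midnight | 0.50 M (fed, over 50 s) | 0.600 M | 12 mM | the fed solution adds 0.25 times the starting volume | 15 min |

north-east run (percent of the L charged)

| time / min | D / % |
|---|---|
| 0.250 | 4 |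
| 0.833 | 15 |
| 1.33 | 20 |
| 2.00 | 21 |
| 3.00 | 25 |

(readings scatter by 1.5 percentage points)

- charges are per starting volume, the dose included; the dosed solution carries all of it
- what was read earlier has a scatter of 1.5 percentage points, one standard deviation
- candidate steps: Q -> 2 Z; L + Z -> G; E + G -> D + Z; 2 Z -> J; D <-> X
- percentages count the whole charge, also what has not yet gone in
- no earlier run changes the charge of Q; that part of a forecast is a guess

- the flask that ends with the higher amount of D, in percent of the L charged, or "neither" when 2 percentage points or less lies between them (spring / midnight / neither)
- final D, as a percentage of the L charged, in spring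
- final D, as a percentage of the L charged, in midnight

Read down, the table shows D at 15% when the feed ended at 0.833 min, and it added 10 percentage points up to 3.00 min. Each D takes one E in E + G -> D + Z, and X comes from D, so I counted the two as one sum.

Spring charges 0.150 M of E on 0.50 M of L, so 30.0% of L can pass that step; I called this ratio of charges the E ceiling, with E as the limiting reagent in spring. Midnight has the feed and the charges of E and L of the north-east run, and its ceiling is 120%. The last reading of D in the north-east run stood below that, so I looked to Q for the slowing. Taking the radical level as the root of [Q], which was a guess, I scaled that reading to 20.4% of D for midnight. For spring I committed to D below 30.0% by the share that goes to X. The readings do not measure X, so I left the order open.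

The forecast said spring, with 27% for spring and 22% for midnight, holding that “E caps D at 30% of L”, and its spring figure stands near what all of E turned into D gives.

The flask that ended higher was midnight, with 23.4% of D against 11.5% in spring.

    Q → 2 Z (k = 0.0280 s⁻¹)
    L + Z → G (k = 1700 L mol⁻¹ s⁻¹)
    E + G → D + Z (k = 16000 L mol⁻¹ s⁻¹)
    2 Z → J (k = 2.30 × 10⁶ L mol⁻¹ s⁻¹)
    D ⇌ X (K = 1.60, k = 0.100 s⁻¹)

In spring at 15.0 min, E stood at 0%, and D and X summed to 30.0%, the ceiling of 30.0%, but X held 18.5% of it. The step D <-> X cost spring 18 points of D. The same count serves the neighbour of midnight with 0.0030 M of Q: E fell to 68.5% of its charge, so 37.8% of L should have passed, and D and X stood at 14.5% and 23.3%.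

(Readings and results are calculated from invented constants, and the scatter is random.)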